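The numbers in the tables are simulated for substances that don't exist.

Product in the cedar run is level from the first reading to the last, so the number to find is how much product a charge of catalyst gives before it stops.

all flasks: substrate 0.80 M; free catalyst 0.13 mol%
- cedar: partner 1.5 equiv; temperature 0 °C; the very flask that is asked about, followed so far
- elm: partner 1.5 equiv; temperature 6 °C; run made earlier
- flask: partner 1.50 equiv; temperature 0 °C; time 30 h

| run | time / h | product / % | substrate / % |
|---|---|---|---|
| cedar | 3.00 | 27.5 | 71.5 |
| cedar | 6.00 | 27.6 | 73.6 |
| cedar | 10.0 | 26.9 | 72.7 |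
| cedar | 15.0 | 27.2 | 73.2 |
| cedar | 20.0 | 27.3 | 73.6 |
| cedar | 25.0 | 27.0 | 72.9 |
| elm | 3.00 | 22.9 | 76.8 |
| elm | 6.00 | 22.4 | 78.5 |
| elm | 10.0 | 22.8 | 77.4 |
| elm | 15.0 | 22.6 | 77.5 |
| elm | 20.0 | 21.6 | 76.7 |
| elm | 25.0 | 22.1 | 76.9 |

(each reading ± 0.5 percentage points)

- what is taken out of product is counted as made
- what was read earlier has a scatter of 0.5 percentage points, one standard deviation
- additions bring no volume worth counting

- dawn: at 30 h add free catalyst, 100% of the amount charged, then wait 15 h
- noon: at 30 h add partner, 50.0% of the amount charged, then wait 15 h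
- midnight: at 30 h raise the temperature by 20 K, then wait 15 h
- autumn: at 30 h take out 90% of the product then present, then wait 15 h
- winter: change nothing and wait 15 h more

1. product, in percent of the substrate first charged, at 30 h
2. which option adds most product ("none" when 2 percentage points or less is all one gets) (dawn / noon / midnight / autumn / winter / none)
3. product present, with what was taken out counted in, in percent of the substrate first charged, after dawn
4. product present, with what was taken out counted in, in percent of the substrate first charged, after noon

1. Yield per catalyst. Cedar's readings average 27.2% of product on a loading of 0.13 mol%, which makes 210 turns; that figure is the turnover number, moles of product per mole of catalyst charged.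

2. Hours of working. Those turns stand complete at the first reading, 3.00 h, so on average the catalyst turned at no less than 70.0 h⁻¹.

3. Hours of standing. From 3.00 h to 25.0 h, cedar's product changes by −0.5 percentage points, with a scatter of 0.5 points on each reading. The flask at 30 h is therefore taken at 27.2%.

4. The choice. The readings do not separate a dead catalyst from an equilibrium. This reckoning commits to a dead catalyst, as a choice and not a finding. On that reading, noon, midnight, autumn and winter add no product, and noon stays at 27.2%. Dawn brings fresh catalyst, and if that charge repeats 210 turns, the flask reaches 54.5%. Dawn is the choice here.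

The forecast differs, holding that "equilibrium is the simpler reading": it gives 27.2%, autumn as best, 27.2% after dawn and 36.5% after noon.

The flask gives 27.2%, with dawn as best, 38.0% after dawn and 27.2% after noon.

    partner + free catalyst ⇌ catalyst intermediate A (K = 0.300 M⁻¹, k = 67.0 M⁻¹ min⁻¹, Ea = 38.0 kJ mol⁻¹, ΔH = −53.0 kJ mol⁻¹)
    catalyst intermediate A ⇌ released group + catalyst intermediate B (K = 0.300 M, k = 100 min⁻¹, Ea = 58.0 kJ mol⁻¹, ΔH = −20.0 kJ mol⁻¹)
    substrate + catalyst intermediate B ⇌ catalyst intermediate C (K = 1.80 M⁻¹, k = 330 M⁻¹ min⁻¹, Ea = 42.0 kJ mol⁻¹, ΔH = −21.0 kJ mol⁻¹)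
    catalyst intermediate C → free catalyst + product (k = 92.0 min⁻¹, Ea = 68.0 kJ mol⁻¹)
    2 free catalyst → spent catalyst A (k = 80.0 M⁻¹ min⁻¹, Ea = 47.0 kJ mol⁻¹)
    catalyst intermediate A + released group → spent catalyst B (k = 1.10 M⁻¹ min⁻¹, Ea = 60.0 kJ mol⁻¹)
    (constants at 0 °C)

In the flask, the half-life of the slowest mode at 30.0 h is 0.307 h, far shorter than the 30 h of waiting, and free catalyst stands at 0%, with spent catalyst A at 57.5% and spent catalyst B at 42.5%. Dawn's charge made 82.6 turns, fewer than the 210 of the first charge, and the flask after dawn stands at 38.0%, less than the reckoned 54.5%. The neighbour charged with 0.600 equiv of partner stands at 17.9%, with free catalyst at 0%, which is 138 turns.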